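## Structural features

The target is a furofuran lignan, a 2,6-diaryl-3,7-dioxabicyclo[3.3.0]octane in which ring A (C7–O–C9'–C8'–C8) and ring B (C7'–O–C9–C8–C8') are two tetrahydrofurans cis-fused through the C8–C8' bond. C7 carries a 3-hydroxy-4,5-dimethoxyphenyl group and C7' a 3,4,5-trimethoxyphenyl group; both lie on the convex (exo) face, each trans to the ring-fusion substituent on its neighbour. The four stereocentres C7, C8, C8' and C7' are contiguous, with configuration 7S,8R,8'R,7'S (1S,3aR,4S,6aR in furo[3,4-c]furan numbering). Apart from one O–H standing in place of one O–CH3, the molecule has a C2 axis through the midpoint of C8–C8'. The fragile sites are the benzylic ether bonds C7–O and C7'–O, each para to a methoxy group: acid ionises them and scrambles exo and endo aryl groups, H2 over Pd/C cleaves them, and the free phenol and the electron-rich rings also restrict the use of oxidants. The real difficulty is to set four adjacent stereocentres in one absolute sense and to tell apart two aryl groups that differ by a single methyl group. The key step exploits the fact that C9–C8–C8'–C9' is a succinic acid unit in reduced form and that C7–C8 and C7'–C8' are aldol bonds from its two α-carbons to two aryl aldehyde carbons, so the hidden C2 axis lets one two-directional operation make both bonds and all four centres.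

## Logic of the disconnections

15 to 14. The O–CH3 bond that distinguishes the two aryl groups is cut. This restores the C2 axis, so every earlier intermediate has half the constitutional and stereochemical problem. The forward methylation cannot choose between two equivalent, remote phenols; it must be run statistically to partial conversion, with 14 recovered and recycled.

14 to 13. The two O–allyl bonds are cut. The phenols must be masked through boron Lewis acid, hydride and sulfonyl chloride chemistry. The forward unmasking must leave C7–O and C7'–O alone, which rules out hydrogenolysis and acid and points to allyl transfer on zerovalent palladium.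

13 to 11 (through 12). The ring bonds O–C9' and O–C9 are cut, not the benzylic bonds C7–O and C7'–O. Both rings open to the acyclic 11 while C7 and C7' keep their oxygen and configuration. The forward step must activate only the two primary hydroxyls, both of them before either ring closes, and the benzylic hydroxyls must act as nucleophiles without ionising.

11 to 10. C9 and C9' are raised to the carboxyl level as N-acyl oxazolidinones. This exposes two β-hydroxy carbonyl units on a succinyl core. The forward reduction must remove both auxiliaries without retro-aldol cleavage or epimerisation at C8 and C8'.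

10 to 4 and two molecules of 7. The C7–C8 and C7'–C8' bonds are cut. All four stereocentres disappear in one cut, and the fragments are 4, which has no backbone stereocentre, and 7. The forward step needs double enolisation with Z geometry at both termini, the same facial control twice, and a second addition that is faster than acyl transfer from the first aldolate.

4 to two molecules of 1 and one of 2. The two N–C(=O) bonds are cut, which leads to two commercial compounds. The forward step must acylate twice, once at each end of 2, without base-induced decomposition of 2.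

7 to 5 and 6. The O–allyl bond is cut; the forward step is a simple phenol alkylation.

## Other disconnections considered

Alternative 1: The cut is C8–C8' together with C7–O and C7'–O, leading back to two molecules of the monolignol A1, (E)-3-[3-(benzyloxy)-4-hydroxy-5-methoxyphenyl]prop-2-en-1-ol. In the forward step a laccase with O2 would make the phenoxyl radicals and a dirigent protein of the (+)-pinoresinol-forming type would guide their 8–8' coupling. The two quinone methides would then be trapped by the primary hydroxyls to give A2.
- In its favour: one operation builds one C–C bond, two C–O bonds, both rings and four stereocentres from an achiral monomer, in water and air. The substituent at C5 also blocks the competing 8–5' coupling.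
- Against it here: the protein recognises a smaller natural substrate, and nothing guarantees that a benzyloxy group at C5 is accepted or that facial control persists; without it the product would be racemic. The protein must be produced and used at high dilution. A2 still needs methylation of both 4-hydroxyls, debenzylation by hydrogenolysis next to the furofuran C–O bonds, and the same statistical methylation.
- Structure: it passes through the same C2-symmetric bisphenol 14, so on the desymmetrisation problem it is the equal of the chosen plan.
- Mechanism: stereocontrol rests on protein–substrate fit that cannot be predicted for A1, whereas the chosen plan relies on an auxiliary whose facial bias follows a well-understood model.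
- Step economy: the key step itself is better (core, rings and stereocentres in one step against three). With the steps to A1 and the three steps after A2 the totals are about equal.

Alternative 2: The cut removes the ring oxygen between C7 and C9', leading back to the cyclobutanone A3, 7-[3-(benzyloxy)-4,5-dimethoxyphenyl]-4-(3,4,5-trimethoxyphenyl)-3-oxabicyclo[3.2.0]heptane-2,6-dione. In the forward step mCPBA would add to the strained ketone and the benzylic carbon C7 would migrate with retention to give the dilactone A4.
- In its favour: ring strain makes the oxidation easy, and migration with retention keeps C7 intact. A4 already carries the two different aryl groups, so no statistical methylation is needed; on this point it is better than the chosen plan.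
- Against it here: both carbons flanking the ketone are secondary, so the regiochemistry depends on the benzylic carbon out-migrating the ring-fusion carbon. C7 in A3 is benzylic and α to a ketone, hence easily epimerised. The key step forms no C–C bond and no stereocentre; the whole stereochemical problem moves into A3, which needs an enantioselective [2+2] route of its own.
- Structure: unsymmetrical from the start, which is better than the chosen plan.
- Mechanism: a dependable oxygen insertion, but it only transfers stereochemistry that an earlier and harder step must create.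
- Step economy: after A4 a reduction to the tetraol and ring closure of the kind used in steps 4 and 5 are still needed, so the end game is equal. The way to A3 is longer than the two steps to 4 and 7.

Alternative 3: The cut is at both aryl–carbon bonds, C7–Ar and C7'–Ar, leading back to the bis-lactol diacetate A5, (1R,5R)-3,7-dioxabicyclo[3.3.0]octane-2,6-diyl diacetate, and the aryltrifluoroborate A6, potassium [3-(benzyloxy)-4,5-dimethoxyphenyl]trifluoroborate. In the forward step BF3·OEt2 would ionise each acetate to a bicyclic oxocarbenium ion, and the aryl group of A6 would add ipso from the convex face to give A7.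
- In its favour: it is the most convergent plan. The aryl groups arrive last, so it is modular. The cis-fused bicycle gives a reliable convex-face bias, and no reduction or ring closure follows.
- Against it here: the benzylic ethers of A7 are themselves ionised by BF3·OEt2, so kinetic exo selectivity can erode by ring opening. The electron-rich arene may react at its free ring positions and not ipso. A5 must be made enantiopure, because its two bridgehead centres are the only source of chirality, and this costs several steps or a resolution. A7 again needs hydrogenolysis beside the furofuran C–O bonds.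
- Structure: it reaches the symmetric bis-ether and the same statistical end, so it is equal there.
- Mechanism: substrate-shape control under Lewis acid that can reverse it, against closed transition states at low temperature in the chosen plan.
- Step economy: better after the key step (two steps to the target against four), worse before it.

Key step: step 3

Remark on the chemistry: the phenol is carried as an allyl ether rather than a benzyl ether, because debenzylation by hydrogenolysis would have to spare the two hydrogenolysis-prone benzylic C–O bonds of the furofuran, whereas allyl is removed by zerovalent palladium under neutral conditions; the skeleton, bond set and configuration of the bis-imide and of the double-aldol product are unaffected, and the (S)-auxiliary, the 7S,8S,8'S,7'S adduct and the 7S,7'S,8R,8'R target correspond centre by centre (C8 and C8' change descriptor on reduction only because C9 loses priority).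

## Route

Step 1
Reactants: 1 (S)-4-benzyl-2-oxazolidinone (2.0 equiv); 2 succinyl chloride (1.0 equiv)
Product: 4 1,4-bis[(S)-4-benzyl-2-oxooxazolidin-3-yl]butane-1,4-dione, via N-lithio oxazolidinone 3 (not isolated)
Conditions: n-BuLi (2.0 equiv), THF, −78 °C; then 2 (1.0 equiv), −78 to 0 °C
Reagents that add atoms: none
Why: Double N-acylation: two molecules of the lithiated oxazolidinone each attack one acid chloride terminus of a single molecule of 2; prior deprotonation avoids amine bases, which would dehydrochlorinate 2, and the auxiliary stereocentre is not involved.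

Step 2
Reactants: 5 3-hydroxy-4,5-dimethoxybenzaldehyde; 6 allyl bromide
Product: 7 3-(allyloxy)-4,5-dimethoxybenzaldehyde
Conditions: K2CO3, DMF, rt
Reagents that add atoms: none
Why: Williamson ether synthesis on a phenoxide with a reactive allylic bromide; the aldehyde is inert to carbonate.

Step 3
Reactants: 4 1,4-bis[(S)-4-benzyl-2-oxooxazolidin-3-yl]butane-1,4-dione; 7 3-(allyloxy)-4,5-dimethoxybenzaldehyde (2.5 equiv)
Product: 10 (4S,4'S)-3,3'-{(2S,3S)-2,3-bis[(S)-[3-(allyloxy)-4,5-dimethoxyphenyl](hydroxy)methyl]butanedioyl}bis(4-benzyloxazolidin-2-one), via bis(dibutylboron) Z,Z-dienolate 8 (not isolated), via bis(dibutylboron) aldolate 9 (not isolated)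
Conditions: Bu2BOTf (2.4 equiv), iPr2NEt (2.8 equiv), CH2Cl2, 0 °C; then 7, −78 to −20 °C; then pH 7 buffer, MeOH, H2O2, 0 °C
Reagents that add atoms: none
Why: Proposed new method: complexation of each imide carbonyl by the boron triflate and deprotonation by the hindered amine (soft enolisation) should turn 4 into the conjugated bis-(Z)-enolate 8, in which both acyl carbons are masked, so that the first aldolate finds no electrophilic carbonyl to lactonise onto before the second C–C bond exists; the closest known reaction type is the auxiliary-controlled boron syn-aldol of N-acyl oxazolidinones, N-succinoyl mono-imides included, together with the double aldol of succinamide dianions with aromatic aldehydes. Each enolate terminus then adds to one molecule of 7 through a closed six-membered chair (Zimmerman–Traxler) transition state with the aryl group equatorial, forming C7–C8 and C7'–C8'. No ring is closed in this step. C8 and C8' are set by the auxiliaries: in the dipole-opposed conformation of each N-acyl oxazolidinone the benzyl group covers one enolate face, and since both auxiliaries are S, both α-carbons are attacked in the same absolute sense, giving the C2-symmetric 8S,8'S pair. C7 and C7' follow from the (Z)-enolate geometry through the chair, which places each carbinol centre syn to its α-centre (7S,8S and 7'S,8'S). The step needs complete double enolisation, reagent control at the second and more hindered enolate over any bias from the centres already formed, and a second addition faster than acyl transfer; pre-forming 8 with excess boron triflate at 0 °C, the chelated and weakly nucleophilic boron aldolate, low temperature and an excess of the non-enolisable aldehyde are meant to secure this. Oxidative work-up releases 10 from 9, and any lactonisation after both additions is harmless because lactone and imide are reduced to the same tetraol in step 4.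

Step 4
Reactants: 10 (4S,4'S)-3,3'-{(2S,3S)-2,3-bis[(S)-[3-(allyloxy)-4,5-dimethoxyphenyl](hydroxy)methyl]butanedioyl}bis(4-benzyloxazolidin-2-one)
Product: 11 (2R,3R)-2,3-bis{(S)-[3-(allyloxy)-4,5-dimethoxyphenyl](hydroxy)methyl}butane-1,4-diol
Conditions: LiBH4, H2O, Et2O/THF, 0 °C to rt
Reagents that add atoms: none
Why: Reductive cleavage of N-acyl oxazolidinones by hydride at the exocyclic carbonyl, assisted by the neighbouring hydroxyl; no enolate is formed, so C8 and C8' keep their configuration, and 1 is released for reuse.

Step 5
Reactants: 11 (2R,3R)-2,3-bis{(S)-[3-(allyloxy)-4,5-dimethoxyphenyl](hydroxy)methyl}butane-1,4-diol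
Product: 13 (1S,3aR,4S,6aR)-1,4-bis[3-(allyloxy)-4,5-dimethoxyphenyl]tetrahydro-1H,3H-furo[3,4-c]furan, via bis(primary mesylate) 12 (not isolated)
Conditions: MsCl (2.2 equiv), pyridine, 0 °C; then rt
Reagents that add atoms: none
Why: The two unhindered primary hydroxyls are sulfonylated at 0 °C before any displacement, and on warming each benzylic hydroxyl closes a ring by an intramolecular Williamson-type 5-exo-tet substitution at C9' and C9. The C7–O and C7'–O bonds are never broken, so both centres are retained, and the cis ring fusion follows from the fixed C8 and C8' configuration.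

Step 6
Reactants: 13 (1S,3aR,4S,6aR)-1,4-bis[3-(allyloxy)-4,5-dimethoxyphenyl]tetrahydro-1H,3H-furo[3,4-c]furan
Product: 14 5,5'-[(1S,3aR,4S,6aR)-tetrahydro-1H,3H-furo[3,4-c]furan-1,4-diyl]bis(2,3-dimethoxyphenol)
Conditions: Pd(PPh3)4 (5 mol %), morpholine, THF, rt
Reagents that add atoms: none
Why: Tsuji–Trost-type allyl transfer: zerovalent palladium ionises each aryl allyl ether to a π-allyl complex and a phenoxide, and morpholine takes up the allyl group; the neutral, non-reducing conditions leave the benzylic ring ethers alone.

Step 7
Reactants: 14 5,5'-[(1S,3aR,4S,6aR)-tetrahydro-1H,3H-furo[3,4-c]furan-1,4-diyl]bis(2,3-dimethoxyphenol)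
Product: 15 2,3-dimethoxy-5-[(1S,3aR,4S,6aR)-4-(3,4,5-trimethoxyphenyl)tetrahydro-1H,3H-furo[3,4-c]furan-1-yl]phenol
Conditions: MeI (1.0 equiv), K2CO3 (1.1 equiv), acetone, rt; stopped at partial conversion, 14 recovered
Reagents that add atoms: iodomethane, CI
Why: Williamson O-methylation of one of two equivalent, non-interacting phenols, which is statistical by nature; starting bisphenol, product and over-methylated ether differ in the number of free phenols and should separate on silica, and no stereocentre is touched.

## Compound list

1 | (S)-4-benzyl-2-oxazolidinone | O=C1OC[C@H](Cc2ccccc2)N1 | starting material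
2 | succinyl chloride | O=C(Cl)CCC(=O)Cl | starting material
3 | lithium (S)-4-benzyl-2-oxooxazolidin-3-ide (not isolated) | [Li]N1[C@@H](Cc2ccccc2)COC1=O | intermediate
4 | 1,4-bis[(S)-4-benzyl-2-oxooxazolidin-3-yl]butane-1,4-dione | O=C(CCC(=O)N1[C@@H](Cc2ccccc2)COC1=O)N1[C@@H](Cc2ccccc2)COC1=O | intermediate
5 | 3-hydroxy-4,5-dimethoxybenzaldehyde | COc1cc(C=O)cc(O)c1OC | starting material
6 | allyl bromide | C=CCBr | starting material
7 | 3-(allyloxy)-4,5-dimethoxybenzaldehyde | COc1cc(C=O)cc(OCC=C)c1OC | intermediate
8 | (1Z,3Z)-1,4-bis[(S)-4-benzyl-2-oxooxazolidin-3-yl]-1,4-bis[(dibutylboranyl)oxy]buta-1,3-diene (not isolated) | CCCCB(CCCC)O/C(N1[C@@H](Cc2ccccc2)COC1=O)=C\C=C(/OB(CCCC)CCCC)N1[C@@H](Cc2ccccc2)COC1=O | intermediate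
9 | bis-O-(dibutylboranyl) aldolate of 10 (not isolated) | COc1cc([C@@H](OB(CCCC)CCCC)[C@@H](C(=O)N2[C@@H](Cc3ccccc3)COC2=O)[C@H](C(=O)N2[C@@H](Cc3ccccc3)COC2=O)[C@H](OB(CCCC)CCCC)c2cc(OC)c(OC)c(OCC=C)c2)cc(OCC=C)c1OC | intermediate
10 | (4S,4'S)-3,3'-{(2S,3S)-2,3-bis[(S)-[3-(allyloxy)-4,5-dimethoxyphenyl](hydroxy)methyl]butanedioyl}bis(4-benzyloxazolidin-2-one) | COc1cc([C@@H](O)[C@@H](C(=O)N2[C@@H](Cc3ccccc3)COC2=O)[C@H](C(=O)N2[C@@H](Cc3ccccc3)COC2=O)[C@H](O)c2cc(OC)c(OC)c(OCC=C)c2)cc(OCC=C)c1OC | intermediate
11 | (2R,3R)-2,3-bis{(S)-[3-(allyloxy)-4,5-dimethoxyphenyl](hydroxy)methyl}butane-1,4-diol | COc1cc([C@@H](O)[C@@H](CO)[C@H](CO)[C@H](O)c2cc(OC)c(OC)c(OCC=C)c2)cc(OCC=C)c1OC | intermediate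
12 | (2R,3R)-2,3-bis{(S)-[3-(allyloxy)-4,5-dimethoxyphenyl](hydroxy)methyl}butane-1,4-diyl dimethanesulfonate (not isolated) | COc1cc([C@@H](O)[C@@H](COS(C)(=O)=O)[C@H](COS(C)(=O)=O)[C@H](O)c2cc(OC)c(OC)c(OCC=C)c2)cc(OCC=C)c1OC | intermediate
13 | (1S,3aR,4S,6aR)-1,4-bis[3-(allyloxy)-4,5-dimethoxyphenyl]tetrahydro-1H,3H-furo[3,4-c]furan | COc1cc([C@H]2OC[C@H]3[C@@H]2CO[C@@H]3c2cc(OC)c(OC)c(OCC=C)c2)cc(OCC=C)c1OC | intermediate
14 | 5,5'-[(1S,3aR,4S,6aR)-tetrahydro-1H,3H-furo[3,4-c]furan-1,4-diyl]bis(2,3-dimethoxyphenol) | COc1cc([C@H]2OC[C@H]3[C@@H]2CO[C@@H]3c2cc(OC)c(OC)c(O)c2)cc(O)c1OC | intermediate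
15 | 2,3-dimethoxy-5-[(1S,3aR,4S,6aR)-4-(3,4,5-trimethoxyphenyl)tetrahydro-1H,3H-furo[3,4-c]furan-1-yl]phenol | COc1cc([C@H]2OC[C@H]3[C@@H]2CO[C@@H]3c2cc(OC)c(OC)c(OC)c2)cc(O)c1OC | target

## Step count and least certain steps

Total step count: 7. Longest linear sequence: 6 steps (steps 1, 3, 4, 5, 6, 7; the branch through step 2 is equally long).

Step 3 (key step, proposed as a new method). The most likely failures are incomplete enolisation of the second imide, or a slow second addition at the hindered enolate that stops at mono-addition. Facial control at the second enolate may also be eroded by the centres formed in the first addition. The fallback uses two ordinary boron syn-aldol reactions in sequence; it sets out from 4 and 7 and returns at 10. One imide of 4 is enolised with one equivalent of Bu2BOTf and iPr2NEt and treated with one equivalent of 7, which should give the mono-adduct (4S,4'S)-3,3'-{(2S)-2-[(S)-[3-(allyloxy)-4,5-dimethoxyphenyl](hydroxy)methyl]butanedioyl}bis(4-benzyloxazolidin-2-one) F1, with unreacted 4 recovered. The hydroxyl is silylated at once (TBSOTf, 2,6-lutidine) to the tert-butyldimethylsilyl ether of the mono-adduct F2, so that it cannot lactonise onto the second imide. A second boron aldol with 7 at the remaining CH2 group (the methine C8 does not enolise under these conditions) should give the mono-O-tert-butyldimethylsilyl ether of the bis-adduct F3, and HF·pyridine then removes the silyl group to give 10.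

Step 4. Hydride may attack the ring carbonyl of the auxiliary instead of the crowded exocyclic carbonyl, and alkoxide-induced retro-aldol cleavage could compete. The fallback sets out from 10 and returns at 11. A catalytic amount of DBU in CH2Cl2 should trigger two 5-exo-trig O-acyl transfers from the imides to the benzylic hydroxyls, releasing 1 and giving the dilactone (1S,2S,5S,6S)-2,6-bis[3-(allyloxy)-4,5-dimethoxyphenyl]-3,7-dioxabicyclo[3.3.0]octane-4,8-dione F4. LiAlH4 in THF then reduces both lactones to 11.

Step 5. Ring closure between the two primary positions (C9–O–C9') competes if the second primary hydroxyl is not sulfonylated before the first displacement starts. Sulfonylation and ionisation at the electron-rich benzylic carbons would cost the configuration at C7 and C7'. The fallback never opens the rings; it sets out from 10 and returns at 13. The dilactone F4, made from 10 with catalytic DBU as in the fallback to step 4, is reduced with i-Bu2AlH at −78 °C to the bis-lactol 2,6-bis[3-(allyloxy)-4,5-dimethoxyphenyl]-3,7-dioxabicyclo[3.3.0]octane-4,8-diol F5 (anomeric mixture). Ionic reduction with Et3SiH and BF3·OEt2 at −78 °C then removes both lactol hydroxyls through oxocarbenium ions at C9 and C9' and gives 13.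

Step 7. The two phenols cannot be distinguished, so at most about half of the material can be mono-methylated per pass on statistical grounds, and over-methylation at the second phenol removes material for good. The fallback moves the statistical event to a step with no dead-end product; it sets out from 13 and returns at 15. The conditions of step 6 are stopped at partial conversion to give the mono-phenol 5-{(1S,3aR,4S,6aR)-4-[3-(allyloxy)-4,5-dimethoxyphenyl]tetrahydro-1H,3H-furo[3,4-c]furan-1-yl}-2,3-dimethoxyphenol F6, while recovered 13 and 14 both stay on the route. Exhaustive methylation (MeI, K2CO3) gives (1S,3aR,4S,6aR)-1-[3-(allyloxy)-4,5-dimethoxyphenyl]-4-(3,4,5-trimethoxyphenyl)tetrahydro-1H,3H-furo[3,4-c]furan F7, and a second allyl transfer with Pd(PPh3)4 and morpholine gives 15.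

Step 1. The half-acylated acid chloride may decompose through ketene formation or fail to acylate a second time, leaving mono-acylated material. The fallback builds the two imide bonds one at a time; it sets out from 1 and returns at 4. Lithiated 1 opens succinic anhydride to 4-[(S)-4-benzyl-2-oxooxazolidin-3-yl]-4-oxobutanoic acid F8. Pivaloyl chloride and Et3N convert it into the mixed anhydride 4-[(S)-4-benzyl-2-oxooxazolidin-3-yl]-4-oxobutanoic pivalic anhydride F9, which acylates a second equivalent of 3 at the less hindered carbonyl to give 4.

## Further compounds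

F1 | step 3 | (4S,4'S)-3,3'-{(2S)-2-[(S)-[3-(allyloxy)-4,5-dimethoxyphenyl](hydroxy)methyl]butanedioyl}bis(4-benzyloxazolidin-2-one) | COc1cc([C@@H](O)[C@@H](C(=O)N2[C@@H](Cc3ccccc3)COC2=O)CC(=O)N2[C@@H](Cc3ccccc3)COC2=O)cc(OCC=C)c1OC
F2 | step 3 | tert-butyldimethylsilyl ether of F1 | COc1cc([C@@H](O[Si](C)(C)C(C)(C)C)[C@@H](C(=O)N2[C@@H](Cc3ccccc3)COC2=O)CC(=O)N2[C@@H](Cc3ccccc3)COC2=O)cc(OCC=C)c1OC
F3 | step 3 | mono-O-tert-butyldimethylsilyl ether of 10 | COc1cc([C@@H](O[Si](C)(C)C(C)(C)C)[C@@H](C(=O)N2[C@@H](Cc3ccccc3)COC2=O)[C@H](C(=O)N2[C@@H](Cc3ccccc3)COC2=O)[C@H](O)c2cc(OC)c(OC)c(OCC=C)c2)cc(OCC=C)c1OC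
F4 | step 4 | (1S,2S,5S,6S)-2,6-bis[3-(allyloxy)-4,5-dimethoxyphenyl]-3,7-dioxabicyclo[3.3.0]octane-4,8-dione | COc1cc([C@H]2OC(=O)[C@H]3[C@@H]2C(=O)O[C@@H]3c2cc(OC)c(OC)c(OCC=C)c2)cc(OCC=C)c1OC
F5 | step 5 | 2,6-bis[3-(allyloxy)-4,5-dimethoxyphenyl]-3,7-dioxabicyclo[3.3.0]octane-4,8-diol, anomeric mixture, other centres as in 13 | COc1cc([C@H]2OC(O)[C@H]3[C@@H]2C(O)O[C@@H]3c2cc(OC)c(OC)c(OCC=C)c2)cc(OCC=C)c1OC
F6 | step 7 | 5-{(1S,3aR,4S,6aR)-4-[3-(allyloxy)-4,5-dimethoxyphenyl]tetrahydro-1H,3H-furo[3,4-c]furan-1-yl}-2,3-dimethoxyphenol | COc1cc([C@H]2OC[C@H]3[C@@H]2CO[C@@H]3c2cc(OC)c(OC)c(OCC=C)c2)cc(O)c1OC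
F7 | step 7 | (1S,3aR,4S,6aR)-1-[3-(allyloxy)-4,5-dimethoxyphenyl]-4-(3,4,5-trimethoxyphenyl)tetrahydro-1H,3H-furo[3,4-c]furan | COc1cc([C@H]2OC[C@H]3[C@@H]2CO[C@@H]3c2cc(OC)c(OC)c(OCC=C)c2)cc(OC)c1OC
F8 | step 1 | 4-[(S)-4-benzyl-2-oxooxazolidin-3-yl]-4-oxobutanoic acid | OC(=O)CCC(=O)N1[C@@H](Cc2ccccc2)COC1=O
F9 | step 1 | 4-[(S)-4-benzyl-2-oxooxazolidin-3-yl]-4-oxobutanoic pivalic anhydride | CC(C)(C)C(=O)OC(=O)CCC(=O)N1[C@@H](Cc2ccccc2)COC1=O
A1 | alternative 1 | (E)-3-[3-(benzyloxy)-4-hydroxy-5-methoxyphenyl]prop-2-en-1-ol | COc1cc(/C=C/CO)cc(OCc2ccccc2)c1O
A2 | alternative 1 | exo,exo-2,6-bis[3-(benzyloxy)-4-hydroxy-5-methoxyphenyl]-3,7-dioxabicyclo[3.3.0]octane | COc1cc([C@H]2OC[C@H]3[C@@H]2CO[C@@H]3c4cc(OC)c(O)c(OCc5ccccc5)c4)cc(OCc6ccccc6)c1O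
A3 | alternative 2 | 7-[3-(benzyloxy)-4,5-dimethoxyphenyl]-4-(3,4,5-trimethoxyphenyl)-3-oxabicyclo[3.2.0]heptane-2,6-dione | COc1cc([C@H]2C(=O)[C@H]3[C@@H]2C(=O)O[C@@H]3c4cc(OC)c(OC)c(OC)c4)cc(OCc5ccccc5)c1OC
A4 | alternative 2 | exo,exo-2-[3-(benzyloxy)-4,5-dimethoxyphenyl]-6-(3,4,5-trimethoxyphenyl)-3,7-dioxabicyclo[3.3.0]octane-4,8-dione | COc1cc([C@H]2OC(=O)[C@H]3[C@@H]2C(=O)O[C@@H]3c4cc(OC)c(OC)c(OC)c4)cc(OCc5ccccc5)c1OC
A5 | alternative 3 | (1R,5R)-3,7-dioxabicyclo[3.3.0]octane-2,6-diyl diacetate | CC(=O)OC1OC[C@H]2[C@@H]1COC2OC(C)=O
A6 | alternative 3 | potassium [3-(benzyloxy)-4,5-dimethoxyphenyl]trifluoroborate | [K+].COc1cc([B-](F)(F)F)cc(OCc2ccccc2)c1OC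
A7 | alternative 3 | exo,exo-2,6-bis[3-(benzyloxy)-4,5-dimethoxyphenyl]-3,7-dioxabicyclo[3.3.0]octane | COc1cc([C@H]2OC[C@H]3[C@@H]2CO[C@@H]3c4cc(OC)c(OC)c(OCc5ccccc5)c4)cc(OCc6ccccc6)c1OC
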